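**Strategy.** The thiolactone ring is taken apart at the two bonds that join it to the arene, C3a–C3 and C7a–C1. Because C3a and C7a are adjacent and each sits beside an oxygen-bearing carbon (C4, C7), the benzo ring maps onto a symmetric 3,6-dioxygenated benzyne, and the C3–S2–C1 unit onto a bifunctional partner: an α-thio ketone carbanion whose sulfur carries a methoxycarbonyl group. One operation (step 9) forms both C–C bonds and closes the five-membered ring. Its precursors are an ortho-silylaryl triflate with two MOM ethers and S-(2-oxoheptyl) O-methyl thiocarbonate. Stereochemistry (C3, C1') follows by reductive dynamic kinetic resolution; the C6 prenyl group comes from an O7 ether by Claisen rearrangement.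

Key step: step 9

Numbering: C1 (carbonyl), S2, C3, C3a, C4–C7, C7a of benzo[c]thiophen-1(3H)-one; C1' is the carbinol carbon of the side chain.

Assumption: in step 10 the ring-bearing C3 substituent is taken to occupy the site of the aryl group in the usual model for aryl alkyl ketones, so the (R,R)-complex should give the 1'R carbinol; if the facial sense proved the reverse, the (S,S)-complex would be used and nothing else would change.

Remark: both aryne-flanking oxygens carry the same protecting group so that the aryne stays symmetric; they are told apart only in step 11, where the C1 carbonyl can chelate O7 but not O4.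

**Step 1**
Reactants: 1 hydroquinone
Product: 2 1,4-bis(methoxymethoxy)benzene
Conditions: NaH, MOMCl, DMF, 0 °C → rt
Reagents that add atoms: chloromethyl methyl ether (MOMCl), COCCl
Why: Williamson-type O-alkylation of both phenoxides with the reactive α-chloro ether gives the bis-acetal, whose oxygens direct the later lithiations and tolerate fluoride, base and hydride.

**Step 2**
Reactants: 2 1,4-bis(methoxymethoxy)benzene
Product: 5 2,5-bis(methoxymethoxy)phenol, via aryllithium 3 (not isolated), via arylboronate 4 (not isolated)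
Conditions: n-BuLi, THF, 0 °C; B(OMe)3, −78 °C → rt; H2O2 (30% aq.), AcOH, 0 °C
Reagents that add atoms: hydrogen peroxide, OO
Why: Directed ortho-metalation by a MOM ether (all four ring C–H are equivalent), borylation and oxidative boron-to-oxygen migration should give the phenol.

**Step 3**
Reactants: 5 2,5-bis(methoxymethoxy)phenol
Product: 6 2,5-bis(methoxymethoxy)phenyl N-(propan-2-yl)carbamate
Conditions: i-PrNCO, Et3N (cat.), CH2Cl2, rt
Reagents that add atoms: isopropyl isocyanate, CC(C)N=C=O
Why: Addition of the phenol to the isocyanate (carbamoylation) installs a strong ortho-director that can later be removed under mild base.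

**Step 4**
Reactants: 6 2,5-bis(methoxymethoxy)phenyl N-(propan-2-yl)carbamate
Product: 10 3,6-bis(methoxymethoxy)-2-(trimethylsilyl)phenyl N-(propan-2-yl)carbamate, via N-silyl carbamate 7 (not isolated), via ortho-lithiated N-silyl carbamate 8 (not isolated), via N,C-disilyl carbamate 9 (not isolated)
Conditions: TMSOTf, TMEDA, Et2O, 0 °C → rt; n-BuLi, TMEDA, −78 °C; TMSCl, −78 °C → rt; aq. NH4Cl
Reagents that add atoms: chlorotrimethylsilane, C[Si](C)(C)Cl
Why: After in situ N-silylation the carbamate directs lithiation (directed ortho-metalation) to its only free ortho carbon, which is also ortho to a MOM ether, and TMSCl traps the aryllithium at −78 °C before an anionic Fries shift can occur, the N-silyl group being lost on aqueous work-up.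

**Step 5**
Reactants: 10 3,6-bis(methoxymethoxy)-2-(trimethylsilyl)phenyl N-(propan-2-yl)carbamate
Product: 12 3,6-bis(methoxymethoxy)-2-(trimethylsilyl)phenyl trifluoromethanesulfonate, via silyl phenol 11 (not isolated)
Conditions: DBU, Et2NH, MeCN, 40 °C; then PhNTf2, rt
Reagents that add atoms: N-phenylbis(trifluoromethanesulfonimide), O=S(=O)(N(c1ccccc1)S(=O)(=O)C(F)(F)F)C(F)(F)F
Why: DBU removes the carbamate N–H so that the aryloxide is expelled (E1cB cleavage, the isocyanate being scavenged by Et2NH), and the hindered phenoxide is then triflated by PhNTf2 in the same flask.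

**Step 6**
Reactants: 13 heptan-2-one
Product: 15 1-bromoheptan-2-one, via bromo ketal 14 (not isolated)
Conditions: Br2, MeOH, −10 → 10 °C; then H2O, rt
Reagents that add atoms: bromine, BrBr; water, O
Why: Bromination of a methyl ketone in methanol is kinetically directed to the methyl group (α-bromination through the less substituted enol ether), the minor 3-bromo isomer being removed by distillation.

**Step 7**
Reactants: 15 1-bromoheptan-2-one
Product: 16 S-(2-oxoheptyl) ethanethioate
Conditions: KSAc, acetone, 0 °C → rt
Reagents that add atoms: potassium thioacetate, CC(=O)[S-].[K+]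
Why: SN2 displacement of the activated primary α-bromo ketone by the soft thioacetate anion.

**Step 8**
Reactants: 16 S-(2-oxoheptyl) ethanethioate; 17 methyl chloroformate
Product: 19 S-(2-oxoheptyl) O-methyl thiocarbonate, via sodium thiolate 18 (not isolated)
Conditions: NaOMe (1.0 equiv), MeOH, −20 °C; then 17, −20 → 0 °C
Reagents that add atoms: none
Why: Methoxide transesterifies the thioacetate to the thiolate, which is S-acylated by the chloroformate far faster than methanol is (Schotten–Baumann-type acylation), so the dimerisation-prone α-mercapto ketone is never isolated.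

**Step 9**
Reactants: 12 3,6-bis(methoxymethoxy)-2-(trimethylsilyl)phenyl trifluoromethanesulfonate; 19 S-(2-oxoheptyl) O-methyl thiocarbonate
Product: 24 rac-3-hexanoyl-4,7-bis(methoxymethoxy)benzo[c]thiophen-1(3H)-one, via cesium enolate 20 (not isolated), via aryne 21 (not isolated), via aryl anion 22 (not isolated), via tetrahedral alkoxide 23 (not isolated)
Conditions: 19 (2 equiv), CsF (3 equiv), MeCN, rt, 12 added over 3 h; then AcOH
Reagents that add atoms: none
Why: Proposed new method: fluoride removes the silyl group of 12 with loss of triflate to give aryne 21 and also deprotonates 19 between ketone and sulfur; enolate 20 adds through carbon to 21 (C3a–C3), aryl anion 22 attacks the thiocarbonate carbonyl (C7a–C1) to give alkoxide 23, and 23 loses methoxide directly or after reversible opening to the ester thiolate and re-closure, the methoxide being consumed by the acidic C3–H of 24. The closest known reactions are the aryne acyl-alkylation of β-keto esters (C-arylation, then carbonyl capture by the aryl anion) and aryne annulations in which the aryl anion acylates on a pendant ester, as in xanthone and indolin-3-one formation. The thiolactone ring closes by 5-exo-trig attack of C7a on the S–C(=O)–OMe carbon. C3 is created but not controlled: flanked by ketone, sulfur and arene it epimerises freely, so 24 is racemic and C3 is set in step 10. The aryl anion must prefer the thiocarbonate carbonyl to the ketone and to protonation, which the five- against four-membered transition state and the only modestly stabilised benzylic α-thio carbanion that ketone capture would have to expel should secure, while the symmetric aryne (each aryne carbon beside a MOM-oxygen-bearing carbon) leaves no regiochemical choice. An excess of 19 and slow addition of 12 keep the aryne scarce, so that neither the enolate of 24 nor a transient thiolate should be arylated.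

**Step 10**
Reactants: 24 rac-3-hexanoyl-4,7-bis(methoxymethoxy)benzo[c]thiophen-1(3H)-one
Product: 25 (3S)-3-[(1R)-1-hydroxyhexyl]-4,7-bis(methoxymethoxy)benzo[c]thiophen-1(3H)-one
Conditions: RuCl(p-cymene)[(R,R)-TsDPEN] (2 mol%), HCO2H/Et3N (1:1), CH2Cl2, 30 °C
Reagents that add atoms: none
Why: Noyori–Ikariya asymmetric transfer hydrogenation with dynamic kinetic resolution: C3 of 24 epimerises through its enol in the amine/formate medium, the catalyst fixes C1' as R, and only the 3S ketone can take hydride on that face anti to the C3–C3a bond (away from the benzo ring and its peri C4 ether, sulfur gauche to the carbonyl oxygen), so C3 is set as S by substrate–catalyst matching.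

**Step 11**
Reactants: 25 (3S)-3-[(1R)-1-hydroxyhexyl]-4,7-bis(methoxymethoxy)benzo[c]thiophen-1(3H)-one
Product: 26 (3S)-7-hydroxy-3-[(1R)-1-hydroxyhexyl]-4-(methoxymethoxy)benzo[c]thiophen-1(3H)-one
Conditions: MgBr2·OEt2 (3 equiv), Et2O/PhMe, 0 °C → rt; aq. NH4Cl
Reagents that add atoms: none
Why: Magnesium held in a six-membered chelate between the C1 carbonyl oxygen and O7 activates only the peri MOM ether toward bromide attack at its methylene carbon (chelation-directed Lewis-acid acetal cleavage), whereas the O4 ether has no such partner.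

**Step 12**
Reactants: 26 (3S)-7-hydroxy-3-[(1R)-1-hydroxyhexyl]-4-(methoxymethoxy)benzo[c]thiophen-1(3H)-one; 27 3-chloro-3-methylbut-1-yne
Product: 28 (3S)-3-[(1R)-1-hydroxyhexyl]-4-(methoxymethoxy)-7-[(2-methylbut-3-yn-2-yl)oxy]benzo[c]thiophen-1(3H)-one
Conditions: DBU (1.3 equiv), CuCl2·2H2O (1 mol%), MeCN, 0 °C
Reagents that add atoms: none
Why: Copper-catalysed propargylic etherification lets the phenoxide attack the tertiary carbon, the phenol being the only oxygen acidic enough for DBU, whose conjugate acid buffers the mixture below the basicity needed to epimerise C3.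

**Step 13**
Reactants: 28 (3S)-3-[(1R)-1-hydroxyhexyl]-4-(methoxymethoxy)-7-[(2-methylbut-3-yn-2-yl)oxy]benzo[c]thiophen-1(3H)-one
Product: 29 (3S)-3-[(1R)-1-hydroxyhexyl]-4-(methoxymethoxy)-7-[(2-methylbut-3-en-2-yl)oxy]benzo[c]thiophen-1(3H)-one
Conditions: H2 (1 atm), Pd/CaCO3 poisoned with Pb(OAc)2, quinoline, EtOAc, rt
Reagents that add atoms: none
Why: Semi-hydrogenation of the terminal alkyne over lead-poisoned palladium (Lindlar-type reduction) should stop at the alkene and leave arene, thiolactone and acetal untouched, the acyl-bound sulfur being only a weak ligand.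

**Step 14**
Reactants: 29 (3S)-3-[(1R)-1-hydroxyhexyl]-4-(methoxymethoxy)-7-[(2-methylbut-3-en-2-yl)oxy]benzo[c]thiophen-1(3H)-one
Product: 31 (3S)-7-hydroxy-3-[(1R)-1-hydroxyhexyl]-4-(methoxymethoxy)-6-(3-methylbut-2-en-1-yl)benzo[c]thiophen-1(3H)-one, via dienone 30 (not isolated)
Conditions: PhMe, 110 °C
Reagents that add atoms: none
Why: Aromatic Claisen rearrangement of the 1,1-dimethylallyl ether can deliver the allyl terminus only to C6, the sole unsubstituted ortho carbon of O7, giving the prenyl group by allylic transposition and, after enolisation of the dienone, the chelated phenol without touching C3 or C1'.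

**Step 15**
Reactants: 31 (3S)-7-hydroxy-3-[(1R)-1-hydroxyhexyl]-4-(methoxymethoxy)-6-(3-methylbut-2-en-1-yl)benzo[c]thiophen-1(3H)-one
Product: 32 asperglaucin A
Conditions: HCl (3 M aq.), THF/i-PrOH, rt → 40 °C
Reagents that add atoms: none
Why: Mild acid-catalysed hydrolysis of the remaining MOM acetal frees O4 under conditions too gentle to cyclise the ortho-prenyl phenol to a chroman or to disturb the two stereocentres.

**Compound list**
1 | hydroquinone | Oc1ccc(O)cc1 | starting material
2 | 1,4-bis(methoxymethoxy)benzene | COCOc1ccc(OCOC)cc1 | intermediate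
3 | [2,5-bis(methoxymethoxy)phenyl]lithium | [Li]c1cc(OCOC)ccc1OCOC | intermediate
4 | dimethyl [2,5-bis(methoxymethoxy)phenyl]boronate | COB(OC)c1cc(OCOC)ccc1OCOC | intermediate
5 | 2,5-bis(methoxymethoxy)phenol | Oc1cc(OCOC)ccc1OCOC | intermediate
6 | 2,5-bis(methoxymethoxy)phenyl N-(propan-2-yl)carbamate | CC(C)NC(=O)Oc1cc(OCOC)ccc1OCOC | intermediate
7 | 2,5-bis(methoxymethoxy)phenyl N-(propan-2-yl)-N-(trimethylsilyl)carbamate | CC(C)N([Si](C)(C)C)C(=O)Oc1cc(OCOC)ccc1OCOC | intermediate
8 | 2-lithio-3,6-bis(methoxymethoxy)phenyl N-(propan-2-yl)-N-(trimethylsilyl)carbamate | CC(C)N([Si](C)(C)C)C(=O)Oc1c([Li])c(OCOC)ccc1OCOC | intermediate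
9 | 3,6-bis(methoxymethoxy)-2-(trimethylsilyl)phenyl N-(propan-2-yl)-N-(trimethylsilyl)carbamate | CC(C)N([Si](C)(C)C)C(=O)Oc1c([Si](C)(C)C)c(OCOC)ccc1OCOC | intermediate
10 | 3,6-bis(methoxymethoxy)-2-(trimethylsilyl)phenyl N-(propan-2-yl)carbamate | CC(C)NC(=O)Oc1c([Si](C)(C)C)c(OCOC)ccc1OCOC | intermediate
11 | 3,6-bis(methoxymethoxy)-2-(trimethylsilyl)phenol | Oc1c([Si](C)(C)C)c(OCOC)ccc1OCOC | intermediate
12 | 3,6-bis(methoxymethoxy)-2-(trimethylsilyl)phenyl trifluoromethanesulfonate | COCOc1ccc(OCOC)c(OS(=O)(=O)C(F)(F)F)c1[Si](C)(C)C | intermediate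
13 | heptan-2-one | CCCCCC(C)=O | starting material
14 | 1-bromo-2,2-dimethoxyheptane | CCCCCC(OC)(OC)CBr | intermediate
15 | 1-bromoheptan-2-one | CCCCCC(=O)CBr | intermediate
16 | S-(2-oxoheptyl) ethanethioate | CCCCCC(=O)CSC(C)=O | intermediate
17 | methyl chloroformate | COC(Cl)=O | starting material
18 | sodium 2-oxoheptane-1-thiolate | CCCCCC(=O)C[S-].[Na+] | intermediate
19 | S-(2-oxoheptyl) O-methyl thiocarbonate | COC(=O)SCC(=O)CCCCC | intermediate
20 | cesium enolate of 19 (drawn as the C1 carbanion) | CCCCCC(=O)[CH-]SC(=O)OC.[Cs+] | intermediate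
21 | 3,6-bis(methoxymethoxy)benzyne | COCOC1=CC=C(OCOC)C#C1 | intermediate
22 | cesium 2-[1-(methoxycarbonylsulfanyl)-2-oxoheptyl]-3,6-bis(methoxymethoxy)benzenide | CCCCCC(=O)C(SC(=O)OC)c1c(OCOC)ccc(OCOC)[c-]1.[Cs+] | intermediate
23 | cesium 3-hexanoyl-1-methoxy-4,7-bis(methoxymethoxy)-1,3-dihydrobenzo[c]thiophen-1-olate | CCCCCC(=O)C1SC([O-])(OC)c2c(OCOC)ccc(OCOC)c21.[Cs+] | intermediate
24 | rac-3-hexanoyl-4,7-bis(methoxymethoxy)benzo[c]thiophen-1(3H)-one | CCCCCC(=O)C1SC(=O)c2c(OCOC)ccc(OCOC)c21 | intermediate
25 | (3S)-3-[(1R)-1-hydroxyhexyl]-4,7-bis(methoxymethoxy)benzo[c]thiophen-1(3H)-one | CCCCC[C@@H](O)[C@H]1SC(=O)c2c(OCOC)ccc(OCOC)c21 | intermediate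
26 | (3S)-7-hydroxy-3-[(1R)-1-hydroxyhexyl]-4-(methoxymethoxy)benzo[c]thiophen-1(3H)-one | CCCCC[C@@H](O)[C@H]1SC(=O)c2c(O)ccc(OCOC)c21 | intermediate
27 | 3-chloro-3-methylbut-1-yne | CC(C)(Cl)C#C | starting material
28 | (3S)-3-[(1R)-1-hydroxyhexyl]-4-(methoxymethoxy)-7-[(2-methylbut-3-yn-2-yl)oxy]benzo[c]thiophen-1(3H)-one | CCCCC[C@@H](O)[C@H]1SC(=O)c2c(OC(C)(C)C#C)ccc(OCOC)c21 | intermediate
29 | (3S)-3-[(1R)-1-hydroxyhexyl]-4-(methoxymethoxy)-7-[(2-methylbut-3-en-2-yl)oxy]benzo[c]thiophen-1(3H)-one | CCCCC[C@@H](O)[C@H]1SC(=O)c2c(OC(C)(C)C=C)ccc(OCOC)c21 | intermediate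
30 | (3S)-3-[(1R)-1-hydroxyhexyl]-4-(methoxymethoxy)-6-(3-methylbut-2-en-1-yl)-3,6-dihydrobenzo[c]thiophene-1,7-dione (C6 undefined) | CCCCC[C@@H](O)[C@H]1SC(=O)C2=C1C(OCOC)=CC(CC=C(C)C)C2=O | intermediate
31 | (3S)-7-hydroxy-3-[(1R)-1-hydroxyhexyl]-4-(methoxymethoxy)-6-(3-methylbut-2-en-1-yl)benzo[c]thiophen-1(3H)-one | CCCCC[C@@H](O)[C@H]1SC(=O)c2c(O)c(CC=C(C)C)cc(OCOC)c21 | intermediate
32 | asperglaucin A, (3S)-4,7-dihydroxy-3-[(1R)-1-hydroxyhexyl]-6-(3-methylbut-2-en-1-yl)benzo[c]thiophen-1(3H)-one | CCCCC[C@@H](O)[C@H]1SC(=O)c2c(O)c(CC=C(C)C)cc(O)c21 | target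

**Step count.** Total: 15 steps. Longest linear sequence: 12 steps (steps 1–5 and 9–15, from hydroquinone); the thiocarbonate arm (steps 6–8) is three steps.

**Steps most likely to fail**

Step 9 (Proposed new method). What may go wrong: migration of the methoxycarbonyl group from sulfur to the enolate oxygen before C-arylation, protonation of the aryl anion before ring closure, or opening of the tetrahedral intermediate to an ester thiolate that is S-arylated faster than it re-closes. The fallback uses known chemistry and sets out from 2. Aryllithium 3, made as in step 2, is quenched with paraformaldehyde to give [2,5-bis(methoxymethoxy)phenyl]methanol F1. The lithium alkoxide of F1 is lithiated with n-BuLi (2.2 equiv) and TMEDA at the carbon between the CH2OLi and MOM groups, carboxylated with CO2 and, on mild acidification, lactonised to 4,7-bis(methoxymethoxy)-2-benzofuran-1(3H)-one F2. Lactone-to-thiolactone exchange with KSAc in DMA at 150 °C gives 4,7-bis(methoxymethoxy)benzo[c]thiophen-1(3H)-one F3. Deprotonation at C3 with LiN(SiMe3)2 at −78 °C and aldol addition to hexanal give 3-(1-hydroxyhexyl)-4,7-bis(methoxymethoxy)benzo[c]thiophen-1(3H)-one F4 as a mixture of racemic diastereomers. Oxidation with Dess–Martin periodinane comes back to the route at 24.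

Step 10. What may go wrong: mismatched facial selection, so that hydride is delivered on the side of the benzo ring and the C3 epimer forms, or slow turnover because sulfur binds ruthenium. The fallback sets out from 24 and uses a reagent-controlled reduction without epimerisation. Catecholborane with (S)-1-methyl-3,3-diphenyltetrahydro-1H,3H-pyrrolo[1,2-c][1,3,2]oxazaborole (Corey–Bakshi–Shibata reduction, PhMe, −40 °C) should fix C1' as R for both C3 epimers, giving 25 together with (3R)-3-[(1R)-1-hydroxyhexyl]-4,7-bis(methoxymethoxy)benzo[c]thiophen-1(3H)-one F5. The two are separated by chromatography, the route is rejoined at 25, and F5 is oxidised back to 24 with Dess–Martin periodinane and recycled.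

Step 13. What may go wrong: poisoning of the palladium surface by the thiolactone sulfur or insertion into the acyl–sulfur bond, so that hydrogenation stalls or becomes unselective. The fallback sets out from 28 and avoids palladium. Hydroboration of the terminal alkyne with dicyclohexylborane (2.2 equiv, THF, 0 °C, one equivalent being taken up by the C1' hydroxyl) gives the (E)-alkenylborane borinate F6, which is not isolated. Protonolysis of the vinyl C–B bond with acetic acid (hydroboration–protonolysis) and aqueous work-up come back to the route at 29.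

**Further compounds**
F1 | step 9 | [2,5-bis(methoxymethoxy)phenyl]methanol | COCOc1ccc(OCOC)c(CO)c1
F2 | step 9 | 4,7-bis(methoxymethoxy)-2-benzofuran-1(3H)-one | COCOc1ccc(OCOC)c2c1COC2=O
F3 | step 9 | 4,7-bis(methoxymethoxy)benzo[c]thiophen-1(3H)-one | COCOc1ccc(OCOC)c2c1CSC2=O
F4 | step 9 | 3-(1-hydroxyhexyl)-4,7-bis(methoxymethoxy)benzo[c]thiophen-1(3H)-one (racemic diastereomer mixture) | CCCCCC(O)C1SC(=O)c2c(OCOC)ccc(OCOC)c21
F5 | step 10 | (3R)-3-[(1R)-1-hydroxyhexyl]-4,7-bis(methoxymethoxy)benzo[c]thiophen-1(3H)-one | CCCCC[C@@H](O)[C@@H]1SC(=O)c2c(OCOC)ccc(OCOC)c21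
F6 | step 13 | (3S)-3-[(1R)-1-(dicyclohexylboranyloxy)hexyl]-7-{[(3E)-4-(dicyclohexylboranyl)-2-methylbut-3-en-2-yl]oxy}-4-(methoxymethoxy)benzo[c]thiophen-1(3H)-one | CCCCC[C@@H](OB(C1CCCCC1)C1CCCCC1)[C@H]1SC(=O)c2c(OC(C)(C)/C=C/B(C3CCCCC3)C3CCCCC3)ccc(OCOC)c21
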